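**Remark.** The three phenols are carried as allyl ethers, because a phenolic silyl ether would not survive the fluoride that releases the ylide. The target ring is (2R,3S,4S), which is the series that anti addition to the (5R)-menthyloxybutenolide from (−)-menthol should deliver. Ring numbering used throughout: O1, C2 (aryl), C3 (CH2O arm), C4 (benzyl arm), C5.

## Retrosynthetic overview

1. The phenols are unmasked last from allyl ethers; the ester C–O bond is cut to give (E)-4-(allyloxy)cinnamic acid and the di-O-allyl lariciresinol-type alcohol 22.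
2. The benzyl arm on C4 is cut at the aryl–CH2 bond: aryl Grignard addition to a C4 aldehyde held as a cis-fused lactol, then radical removal of the benzylic hydroxyl.
3. Feature used: the tetrahydrofuran ring O1–C2–C3–C4–C5 with cis one-carbon arms on C3 (CH2O) and C4 (CH2Ar). The two arms are tied back as the carbonyl carbon and the acetal carbon of a butenolide, which leaves C2–O1–C5 as a carbonyl ylide.
4. Key disconnection: C2–C3 and C4–C5, by [3+2] cycloaddition of the aryl carbonyl ylide (from an α-chloro silylmethyl ether of O-allylvanillin) to (5R)-5-menthyloxyfuran-2(5H)-one.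
5. Ring order: butenolide ring (step 5), tetrahydrofuran ring (step 6, the only ring of the target core), lactone opened (step 7); a temporary lactol ring (step 9) is opened in step 11.

Key step: step 6

## Route

Step 1
Reactants: 1 vanillin
Product: 2 4-(allyloxy)-3-methoxybenzaldehyde
Conditions: allyl bromide, K2CO3, DMF, 50 °C
Reagents that add atoms: allyl bromide C=CCBr
Why: Williamson ether synthesis on the phenoxide; the aryl allyl ether is inert to fluoride, hydride, Grignard and tin hydride conditions and can be removed at the end under neutral conditions.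

Step 2
Reactants: 2 4-(allyloxy)-3-methoxybenzaldehyde; 3 (trimethylsilyl)methanol
Product: 4 1-(allyloxy)-4-{bis[(trimethylsilyl)methoxy]methyl}-2-methoxybenzene
Conditions: 3 (2.5 equiv), p-TsOH·H2O (cat.), toluene, reflux, Dean–Stark trap
Reagents that add atoms: none
Why: Acid-catalysed acetalisation driven by azeotropic removal of water; it installs the silylmethyl group whose carbon becomes C5.

Step 3
Reactants: 4 1-(allyloxy)-4-{bis[(trimethylsilyl)methoxy]methyl}-2-methoxybenzene
Product: 5 racemic 1-(allyloxy)-4-{chloro[(trimethylsilyl)methoxy]methyl}-2-methoxybenzene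
Conditions: AcCl (1.2 equiv), SOCl2 (cat.), CH2Cl2, 0 °C to rt; volatiles removed in vacuo, used crude
Reagents that add atoms: acetyl chloride CC(Cl)=O
Why: Acetal–acyl chloride exchange (one acetal oxygen is acetylated and chloride captures the aryl-stabilised oxocarbenium ion) is the standard entry to α-chloro ethers; the chloride-bearing carbon is racemic, which does not matter because it becomes the planar ylide terminus.

Step 4
Reactants: 6 furfural
Product: 7 racemic 5-hydroxyfuran-2(5H)-one
Conditions: O2, visible light, rose bengal (C20H2Cl4I4Na2O5, cat.), MeOH, rt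
Reagents that add atoms: oxygen O=O
Why: Sensitised photooxygenation: singlet oxygen adds [4+2] to the furan and methanolysis of the endoperoxide expels the formyl carbon as methyl formate.

Step 5
Reactants: 7 racemic 5-hydroxyfuran-2(5H)-one; 8 (1R,2S,5R)-menthol
Product: 9 (5R)-5-[(1R,2S,5R)-menthyloxy]furan-2(5H)-one
Conditions: p-TsOH·H2O (cat.), toluene, reflux, Dean–Stark trap; crystallisation from hexane at −20 °C; mother liquor re-equilibrated with p-TsOH and recrystallised
Reagents that add atoms: none
Why: Acid-catalysed acetal formation gives both C5 epimers, and the (5R) epimer should be obtained pure by crystallisation, with acid epimerisation of the mother liquor recycling the other (crystallisation-driven resolution of the acetal centre).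

Step 6
Reactants: 5 racemic 1-(allyloxy)-4-{chloro[(trimethylsilyl)methoxy]methyl}-2-methoxybenzene; 9 (5R)-5-[(1R,2S,5R)-menthyloxy]furan-2(5H)-one
Product: 11 (1R,4R,5S,8R)-8-[4-(allyloxy)-3-methoxyphenyl]-4-[(1R,2S,5R)-menthyloxy]-3,7-dioxabicyclo[3.3.0]octan-2-one (cis-fused; aryl exo; menthyloxy exo), via aryl carbonyl ylide 10 (not isolated)
Conditions: CsF (3 equiv, dried), MeCN, rt; 5 (1.5 equiv) added slowly to 9 and CsF
Reagents that add atoms: none
Why: Fluoride attacks silicon in the ionised α-chloro ether (1,3-elimination) and releases the non-stabilised carbonyl ylide 10, which adds in a concerted suprafacial 1,3-dipolar [3+2] cycloaddition to the electron-poor C3=C4 alkene of 9; the closest known reaction type is the cycloaddition of silicon-derived non-stabilised carbonyl ylides to acrylate-type alkenes, together with the anti-selective dipolar cycloadditions of 5-alkoxyfuran-2(5H)-ones. The tetrahydrofuran ring is closed by an intermolecular two-bond annulation in which C2–C3 and C4–C5 form in the same event on one face of the alkene. C4 is set by approach of the dipole anti to the menthyloxy group on the neighbouring acetal carbon, C3 follows as cis to C4 because the addition is suprafacial on a cis alkene, and C2 is set by exo placement of the aryl group on the convex face, away from the lactone ring. The step needs facial selectivity (the menthyloxy group shields one face), regioselectivity (the unsubstituted CH2 terminus has the larger HOMO coefficient and should bond to the β-carbon, which has the larger LUMO coefficient, and this also keeps the aryl terminus away from the acetal substituent) and exo selectivity (steric preference, and the exo isomer is also the more stable one).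

Step 7
Reactants: 11 the cycloadduct
Product: 12 methyl (2R,3R,4S)-2-[4-(allyloxy)-3-methoxyphenyl]-4-(dimethoxymethyl)tetrahydrofuran-3-carboxylate
Conditions: MeOH, HC(OMe)3, p-TsOH·H2O (cat.), 40 °C; then NaHCO3
Reagents that add atoms: methanol CO; trimethyl orthoformate COC(OC)OC (water scavenger and alternative methoxy donor)
Why: Acid-catalysed methanolysis of the acylal: the lactone carboxylate leaves from the acetal carbon, which becomes the dimethyl acetal, and Fischer esterification with orthoformate as water scavenger gives the methyl ester and frees menthol; no stereocentre is touched because C3 does not enolise under these conditions.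

Step 8
Reactants: 12 the ester acetal
Product: 13 [(2R,3S,4S)-2-[4-(allyloxy)-3-methoxyphenyl]-4-(dimethoxymethyl)tetrahydrofuran-3-yl]methanol
Conditions: LiAlH4, THF, 0 °C; H2O, aq. NaOH work-up
Reagents that add atoms: none
Why: Hydride reduction of the ester to the primary alcohol is fast at 0 °C, while the dimethyl acetal, the benzylic ether and the aryl allyl ethers are inert.

Step 9
Reactants: 13 the hydroxy acetal
Product: 14 (1S,5S,6R)-6-[4-(allyloxy)-3-methoxyphenyl]-3,7-dioxabicyclo[3.3.0]octan-2-ol (cis-fused lactol, both anomers)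
Conditions: 1 M HCl, THF, rt
Reagents that add atoms: water O
Why: Acetal hydrolysis; the cis CH2OH captures the C4 aldehyde as a cis-fused lactol, which protects C4 against epimerisation because only the cis isomer can close the ring.

Step 10
Reactants: 15 4-bromo-2-methoxyphenol
Product: 16 1-(allyloxy)-4-bromo-2-methoxybenzene
Conditions: allyl bromide, K2CO3, DMF, 50 °C
Reagents that add atoms: allyl bromide C=CCBr
Why: Williamson ether synthesis, giving the same phenol protection as on the other aryl ring.

Step 11
Reactants: 14 the lactol; 16 1-(allyloxy)-4-bromo-2-methoxybenzene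
Product: 18 [(2R,3S,4S)-2-[4-(allyloxy)-3-methoxyphenyl]-4-{[4-(allyloxy)-3-methoxyphenyl](hydroxy)methyl}tetrahydrofuran-3-yl]methanol (both carbinol epimers), via [4-(allyloxy)-3-methoxyphenyl]magnesium bromide 17 (not isolated)
Conditions: 16, Mg, I2 (cat.), THF, 40 °C; then 14 (3.5 equiv of 17 per 14), THF, 0 °C to rt; aq. NH4Cl
Reagents that add atoms: none
Why: Grignard addition to a lactol: the first equivalent deprotonates the lactol, the magnesium lactolate opens to the aldehyde and the aryl Grignard adds faster than it enolises it; the new carbinol centre is not controlled and is removed in step 14.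

Step 12
Reactants: 18 the diol
Product: 19 (2R,3S,4S) primary tert-butyldimethylsilyl ether of 18, with the secondary benzylic hydroxyl free
Conditions: TBSCl (1.1 equiv), imidazole, CH2Cl2, 0 °C
Reagents that add atoms: tert-butyldimethylsilyl chloride CC(C)(C)[Si](C)(C)Cl
Why: Silylation should be selective for the primary hydroxyl over the hindered secondary benzylic one.

Step 13
Reactants: 19 the mono-silyl ether
Product: 20 O-phenyl thionocarbonate of the benzylic hydroxyl of 19
Conditions: PhOC(S)Cl, pyridine, DMAP (cat.), CH2Cl2, 0 °C to rt; used without delay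
Reagents that add atoms: O-phenyl chlorothionoformate S=C(Cl)Oc1ccccc1
Why: Thioacylation of the secondary alcohol under mild base gives the radical precursor for a Barton–McCombie deoxygenation without strongly basic conditions.

Step 14
Reactants: 20 the thionocarbonate
Product: 21 tert-butyl{[(2R,3S,4S)-2-[4-(allyloxy)-3-methoxyphenyl]-4-[4-(allyloxy)-3-methoxybenzyl]tetrahydrofuran-3-yl]methoxy}dimethylsilane
Conditions: Bu3SnH, AIBN (cat.), toluene, 80 °C
Reagents that add atoms: none
Why: Barton–McCombie deoxygenation: the stannyl radical adds to C=S, β-scission gives the benzylic radical and hydrogen transfer from Bu3SnH gives the CH2; no cation is formed, so the benzylic C2–O1 ether, the silyl ether and the allyl ethers should survive.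

Step 15
Reactants: 21 the deoxygenated silyl ether
Product: 22 [(2R,3S,4S)-2-[4-(allyloxy)-3-methoxyphenyl]-4-[4-(allyloxy)-3-methoxybenzyl]tetrahydrofuran-3-yl]methanol
Conditions: Bu4NF, THF, rt
Reagents that add atoms: none
Why: Fluoride cleavage of the alkyl silyl ether; the aryl allyl ethers are inert to fluoride.

Step 16
Reactants: 23 p-coumaric acid
Product: 25 (E)-3-[4-(allyloxy)phenyl]acrylic acid, via allyl (E)-4-(allyloxy)cinnamate 24 (not isolated)
Conditions: allyl bromide (2.5 equiv), K2CO3, acetone, reflux; then NaOH, MeOH/H2O, 50 °C; then aq. HCl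
Reagents that add atoms: allyl bromide C=CCBr
Why: Double Williamson-type O-allylation (carboxylate and phenoxide) followed by saponification of the allyl ester; the aryl allyl ether and the E-alkene are stable to hydroxide.

Step 17
Reactants: 22 the primary alcohol; 25 (E)-3-[4-(allyloxy)phenyl]acrylic acid
Product: 26 [(2R,3S,4S)-2-[4-(allyloxy)-3-methoxyphenyl]-4-[4-(allyloxy)-3-methoxybenzyl]tetrahydrofuran-3-yl]methyl (E)-3-[4-(allyloxy)phenyl]acrylate
Conditions: DCC, DMAP (cat.), CH2Cl2, 0 °C to rt
Reagents that add atoms: none
Why: Steglich esterification (O-acylisourea, acyl transfer by DMAP) of the only free hydroxyl; the alkene geometry and the ring stereocentres are not involved.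

Step 18
Reactants: 26 the tri-O-allyl ester
Product: 27 lariciresinol p-coumarate, [(2R,3S,4S)-2-(4-hydroxy-3-methoxyphenyl)-4-(4-hydroxy-3-methoxybenzyl)tetrahydrofuran-3-yl]methyl (E)-3-(4-hydroxyphenyl)acrylate
Conditions: Pd(PPh3)4 (cat.), morpholine (excess), THF, rt
Reagents that add atoms: none
Why: Tsuji–Trost-type deallylation: zerovalent palladium ionises each aryl allyl ether to a π-allyl complex and a phenoxide, and morpholine traps the allyl group; the neutral conditions should spare the cinnamate ester, the E-alkene and the acid-sensitive benzylic ether.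

## Compound list

1 | vanillin | COc1cc(C=O)ccc1O | starting material
2 | 4-(allyloxy)-3-methoxybenzaldehyde | COc1cc(C=O)ccc1OCC=C | intermediate
3 | (trimethylsilyl)methanol | C[Si](C)(C)CO | starting material
4 | 1-(allyloxy)-4-{bis[(trimethylsilyl)methoxy]methyl}-2-methoxybenzene | COc1cc(C(OC[Si](C)(C)C)OC[Si](C)(C)C)ccc1OCC=C | intermediate
5 | racemic 1-(allyloxy)-4-{chloro[(trimethylsilyl)methoxy]methyl}-2-methoxybenzene | COc1cc(C(Cl)OC[Si](C)(C)C)ccc1OCC=C | intermediate
6 | furfural | O=Cc1ccco1 | starting material
7 | racemic 5-hydroxyfuran-2(5H)-one | O=C1C=CC(O)O1 | intermediate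
8 | (1R,2S,5R)-menthol | CC(C)[C@@H]1CC[C@@H](C)C[C@H]1O | starting material
9 | (5R)-5-[(1R,2S,5R)-menthyloxy]furan-2(5H)-one | O=C1C=C[C@H](O[C@@H]2C[C@H](C)CC[C@H]2C(C)C)O1 | intermediate
10 | aryl carbonyl ylide, [4-(allyloxy)-3-methoxybenzylidene]oxonium methylide | COc1cc(C=[O+][CH2-])ccc1OCC=C | intermediate (not isolated)
11 | (1R,4R,5S,8R)-8-[4-(allyloxy)-3-methoxyphenyl]-4-[(1R,2S,5R)-menthyloxy]-3,7-dioxabicyclo[3.3.0]octan-2-one | O=C1O[C@@H](O[C@@H]3C[C@H](C)CC[C@H]3C(C)C)[C@@H]2CO[C@@H](c3ccc(OCC=C)c(OC)c3)[C@H]12 | intermediate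
12 | methyl (2R,3R,4S)-2-[4-(allyloxy)-3-methoxyphenyl]-4-(dimethoxymethyl)tetrahydrofuran-3-carboxylate | COC(OC)[C@@H]1CO[C@@H](c2ccc(OCC=C)c(OC)c2)[C@@H]1C(=O)OC | intermediate
13 | [(2R,3S,4S)-2-[4-(allyloxy)-3-methoxyphenyl]-4-(dimethoxymethyl)tetrahydrofuran-3-yl]methanol | COC(OC)[C@@H]1CO[C@@H](c2ccc(OCC=C)c(OC)c2)[C@@H]1CO | intermediate
14 | (1S,5S,6R)-6-[4-(allyloxy)-3-methoxyphenyl]-3,7-dioxabicyclo[3.3.0]octan-2-ol (anomeric mixture) | OC1[C@@H]2CO[C@@H](c3ccc(OCC=C)c(OC)c3)[C@@H]2CO1 | intermediate
15 | 4-bromo-2-methoxyphenol | COc1cc(Br)ccc1O | starting material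
16 | 1-(allyloxy)-4-bromo-2-methoxybenzene | COc1cc(Br)ccc1OCC=C | intermediate
17 | [4-(allyloxy)-3-methoxyphenyl]magnesium bromide | COc1cc([Mg]Br)ccc1OCC=C | intermediate (not isolated)
18 | [(2R,3S,4S)-2-[4-(allyloxy)-3-methoxyphenyl]-4-{[4-(allyloxy)-3-methoxyphenyl](hydroxy)methyl}tetrahydrofuran-3-yl]methanol (both carbinol epimers) | COc1cc(C(O)[C@@H]2CO[C@@H](c3ccc(OCC=C)c(OC)c3)[C@@H]2CO)ccc1OCC=C | intermediate
19 | primary tert-butyldimethylsilyl ether of 18 | COc1cc(C(O)[C@@H]2CO[C@@H](c3ccc(OCC=C)c(OC)c3)[C@@H]2CO[Si](C)(C)C(C)(C)C)ccc1OCC=C | intermediate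
20 | O-phenyl thionocarbonate of 19 | COc1cc(C(OC(=S)Oc4ccccc4)[C@@H]2CO[C@@H](c3ccc(OCC=C)c(OC)c3)[C@@H]2CO[Si](C)(C)C(C)(C)C)ccc1OCC=C | intermediate
21 | tert-butyl{[(2R,3S,4S)-2-[4-(allyloxy)-3-methoxyphenyl]-4-[4-(allyloxy)-3-methoxybenzyl]tetrahydrofuran-3-yl]methoxy}dimethylsilane | COc1cc(C[C@@H]2CO[C@@H](c3ccc(OCC=C)c(OC)c3)[C@@H]2CO[Si](C)(C)C(C)(C)C)ccc1OCC=C | intermediate
22 | [(2R,3S,4S)-2-[4-(allyloxy)-3-methoxyphenyl]-4-[4-(allyloxy)-3-methoxybenzyl]tetrahydrofuran-3-yl]methanol | COc1cc(C[C@@H]2CO[C@@H](c3ccc(OCC=C)c(OC)c3)[C@@H]2CO)ccc1OCC=C | intermediate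
23 | p-coumaric acid | O=C(O)/C=C/c1ccc(O)cc1 | starting material
24 | allyl (E)-3-[4-(allyloxy)phenyl]acrylate | C=CCOC(=O)/C=C/c1ccc(OCC=C)cc1 | intermediate (not isolated)
25 | (E)-3-[4-(allyloxy)phenyl]acrylic acid | O=C(O)/C=C/c1ccc(OCC=C)cc1 | intermediate
26 | [(2R,3S,4S)-2-[4-(allyloxy)-3-methoxyphenyl]-4-[4-(allyloxy)-3-methoxybenzyl]tetrahydrofuran-3-yl]methyl (E)-3-[4-(allyloxy)phenyl]acrylate | COc1cc(C[C@@H]2CO[C@@H](c3ccc(OCC=C)c(OC)c3)[C@@H]2COC(=O)/C=C/c2ccc(OCC=C)cc2)ccc1OCC=C | intermediate
27 | lariciresinol p-coumarate | COc1cc(C[C@@H]2CO[C@@H](c3ccc(O)c(OC)c3)[C@@H]2COC(=O)/C=C/c2ccc(O)cc2)ccc1O | target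

## Step count and risks

Total step count: 18. Longest linear sequence: 14 steps (1, 2, 3, 6, 7, 8, 9, 11, 12, 13, 14, 15, 17, 18, from vanillin).

**Step 6 (cycloaddition).** The ylide may add with incomplete exo/endo control, placing the aryl group on the concave face at C2; regiocontrol may also erode, or the ylide may be lost to self-condensation. The fallback sets out from 5 and 9 and comes back at 12. It gives up kinetic control of C2 and sets this centre thermodynamically: the cycloaddition is run as before, and the endo-aryl cycloadduct F1 is taken through the methanolysis of step 7 to the 2,3-cis ester F2. F2 is then held with p-TsOH in MeOH/HC(OMe)3 at 60 °C. Reversible ionisation of the benzylic C2–O1 bond, with methanol as a reversible trap and reclosure by the C5 hydroxyl, should drain the material into the less crowded 2,3-trans ester 12; this is the known acid epimerisation of 2-aryltetrahydrofuran lignans.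

**Step 13 (with step 14, benzylic deoxygenation).** The electron-rich benzylic thionocarbonate may ionise before the radical step. That would lead to oxygen-to-sulfur rearrangement, elimination, or capture of the cation by the cis CH2O-silyl oxygen to close a second tetrahydrofuran ring. The fallback sets out from lactol 14 (and aryl bromide 16 for the boron partner) and comes back at 22. It never places a leaving group on the benzylic carbon: 14 is condensed with TsNHNH2 in MeOH to give the hydroxy N-tosylhydrazone F3. Grignard reagent 17 (from 16) is quenched with B(OMe)3 and hydrolysed to [4-(allyloxy)-3-methoxyphenyl]boronic acid F4. Heating F3 with F4 and K2CO3 in dioxane at 110 °C (metal-free reductive coupling through the diazoalkane, 1,2-shift to boron and protodeboronation) should give 22 directly, bypassing steps 11 to 15.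

**Step 7 (methanolysis).** The opening may stall at the cyclic 5-methoxy lactone (pseudo-ester), which step 8 would over-reduce, or prolonged acid may erode the C2 configuration. The fallback sets out from 11 and comes back at 14. It traps the masked aldehyde as a dithioacetal instead of an O,O-acetal: ethane-1,2-dithiol and BF3·OEt2 in CH2Cl2 at −20 °C should convert 11 into the dithiolane acid F5 with release of menthol. LiAlH4 in THF reduces the acid to the dithiolane alcohol F6. MeI and CaCO3 in aqueous MeCN then hydrolyse the dithiolane, and the hydroxy aldehyde closes to lactol 14, bypassing steps 7 to 9.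

## Further compounds

F1 | step 6 | (1R,4R,5S,8S)-8-[4-(allyloxy)-3-methoxyphenyl]-4-[(1R,2S,5R)-menthyloxy]-3,7-dioxabicyclo[3.3.0]octan-2-one (endo-aryl cycloadduct) | O=C1O[C@@H](O[C@@H]3C[C@H](C)CC[C@H]3C(C)C)[C@@H]2CO[C@H](c3ccc(OCC=C)c(OC)c3)[C@H]12
F2 | step 6 | methyl (2S,3R,4S)-2-[4-(allyloxy)-3-methoxyphenyl]-4-(dimethoxymethyl)tetrahydrofuran-3-carboxylate (2,3-cis ester) | COC(OC)[C@@H]1CO[C@H](c2ccc(OCC=C)c(OC)c2)[C@@H]1C(=O)OC
F3 | step 13 | N-tosylhydrazone of the open hydroxy aldehyde form of 14 | Cc1ccc(cc1)S(=O)(=O)NN=C[C@@H]2CO[C@@H](c3ccc(OCC=C)c(OC)c3)[C@@H]2CO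
F4 | step 13 | [4-(allyloxy)-3-methoxyphenyl]boronic acid | COc1cc(B(O)O)ccc1OCC=C
F5 | step 7 | (2R,3R,4S)-2-[4-(allyloxy)-3-methoxyphenyl]-4-(1,3-dithiolan-2-yl)tetrahydrofuran-3-carboxylic acid | S1CCSC1[C@@H]2CO[C@@H](c3ccc(OCC=C)c(OC)c3)[C@@H]2C(=O)O
F6 | step 7 | [(2R,3S,4S)-2-[4-(allyloxy)-3-methoxyphenyl]-4-(1,3-dithiolan-2-yl)tetrahydrofuran-3-yl]methanol | S1CCSC1[C@@H]2CO[C@@H](c3ccc(OCC=C)c(OC)c3)[C@@H]2CO
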